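**Plan**

- Half A is the 4,5-dimethoxy-7-methylnaphthalen-2-ol unit (joined at A-C1) and half B the 5-methoxy-2-methylnaphthalene-4,6-diol unit (joined at B-C1). In half B the aryl-bearing B-C1 and the hydroxylated B-C4 lie para in the ring B-C1/B-C2/B-C3/B-C4/B-C4a/B-C8a, which is the pattern a 4-aryl-4-hydroxy-1-tetralone leaves on losing water.
- Retrosynthesis: remove two isopropyl ethers, rehydrate across B-C1/B-C2, then cut the B-C1 to B-C2 bond to reach a diaryl ketone with an ortho (E)-crotonoyl group. That keto enone is cut at the carbonyl–propenyl bond and at the bond from the future B-C1 to B-C8a, back to a 3-arylphthalide, a benzamide and the half A aldehyde.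
- Forward: the half A naphthalene is closed first by Claisen condensation of a toluate-derived keto ester and formylated at A-C1; the benzene core of half B comes from 2-isopropoxyphenol by anionic ortho-Fries rearrangement.
- The pieces are joined by ortho-lithiation and aldehyde addition (phthalide); propenyllithium opens the lactone, oxidation gives the keto enone, cathodic cyclization closes the last ring, acid aromatizes it, and BCl3 frees the two phenols.
- Stereochemistry: the target has no stereocentre; the sp3 centres of the intermediates are racemic and are erased, and the biaryl axis appears only on aromatization.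

Key step: step 13

Remark: the target is drawn without an axial descriptor, so the tetra-ortho-substituted biaryl is taken to be required as the racemate.
Remark: in step 13 the electrons come from the cathode of a divided cell; the anodic counter-reaction takes place in the separated anolyte and is left out of the equation of that step.
Abbreviation used in the step lines: ArA = 4,5-dimethoxy-7-methyl-2-(propan-2-yloxy)naphthalen-1-yl.

**Route**

Step 1
Reactants: 1 1-methoxy-3,5-dimethylbenzene (3,5-dimethylanisole)
Product: 3 methyl 2-methoxy-4,6-dimethylbenzoate, via ortho-lithiated anisole 2 (not isolated)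
Conditions: n-BuLi, TMEDA, Et2O, 0 °C → rt; cannulated into ClCO2Me (excess), THF, −78 °C
Reagents that add atoms: methyl chloroformate, COC(=O)Cl
Why: Directed ortho-metalation, in which the methoxy group steers n-BuLi/TMEDA to the ring carbon between OMe and CH3 (the two ortho sites are equivalent), and inverse quench with the chloroformate should give a doubly ortho-substituted ester too hindered to accept a second aryllithium.

Step 2
Reactants: 3 methyl 2-methoxy-4,6-dimethylbenzoate
Product: 5 methyl 2-methoxy-4-methyl-6-(2-oxopropyl)benzoate, via benzylic lithio toluate 4 (not isolated)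
Conditions: LDA, THF, −78 °C; then MeC(O)N(OMe)Me, −78 → 0 °C; H2O
Reagents that add atoms: N-methoxy-N-methylacetamide, CON(C)C(C)=O
Why: Lateral lithiation of an ortho-toluate (the ester-bound amide base takes a proton from the ortho methyl, not the para one) followed by Weinreb amide acylation, whose chelated tetrahedral intermediate withholds the ketone until work-up.

Step 3
Reactants: 5 methyl 2-methoxy-4-methyl-6-(2-oxopropyl)benzoate
Product: 6 8-methoxy-6-methylnaphthalene-1,3-diol
Conditions: NaH, THF, 0 °C → reflux; then 1 M HCl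
Reagents that add atoms: none
Why: Intramolecular Claisen (Dieckmann-type) condensation, in which the methyl-side ketone enolate reached by equilibration attacks the ester in a six-membered closure and enolization of the diketone to the aromatic naphthalenediolate drives the reaction.

Step 4
Reactants: 6 8-methoxy-6-methylnaphthalene-1,3-diol
Product: 7 8-methoxy-6-methyl-3-(propan-2-yloxy)naphthalen-1-ol
Conditions: HCl (gas, cat.), i-PrOH, 50 °C
Reagents that add atoms: propan-2-ol, CC(C)O
Why: Acid-catalysed etherification of a naphthalene-1,3-diol through its keto tautomer (vinylogous acid to vinylogous ester), which should occur at the C3 oxygen only because C1 is peri-hindered by the C8 methoxy group and its hydroxyl is hydrogen-bonded to it.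

Step 5
Reactants: 7 8-methoxy-6-methyl-3-(propan-2-yloxy)naphthalen-1-ol
Product: 8 1,8-dimethoxy-6-methyl-3-(propan-2-yloxy)naphthalene
Conditions: MeI, K2CO3, DMF, 40 °C
Reagents that add atoms: iodomethane, CI
Why: Williamson O-methylation of the one remaining, hydrogen-bonded peri naphthol, the only acidic site in the molecule.

Step 6
Reactants: 8 1,8-dimethoxy-6-methyl-3-(propan-2-yloxy)naphthalene
Product: 10 4,5-dimethoxy-7-methyl-2-(propan-2-yloxy)naphthalene-1-carbaldehyde, via aryl iminium salt 9 (not isolated)
Conditions: POCl3, DMF, 0 → 50 °C; then H2O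
Reagents that add atoms: N,N-dimethylformamide, CN(C)C=O; water, O
Why: Vilsmeier–Haack formylation, in which the chloroiminium ion should attack C4 of 8, the alpha position para to the C1 methoxy and ortho to the C3 isopropoxy group, which is more activated than the singly activated C5 and less crowded than C2 between two alkoxy groups.

Step 7
Reactants: 11 2-(propan-2-yloxy)phenol
Product: 12 2-(propan-2-yloxy)phenyl N,N-diethylcarbamate
Conditions: ClC(O)NEt2, K2CO3, MeCN, reflux
Reagents that add atoms: N,N-diethylcarbamoyl chloride, CCN(CC)C(=O)Cl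
Why: O-carbamoylation of the phenoxide (acyl substitution), which installs the directing group for the following metalation.

Step 8
Reactants: 12 2-(propan-2-yloxy)phenyl N,N-diethylcarbamate
Product: 14 N,N-diethyl-2-hydroxy-3-(propan-2-yloxy)benzamide, via ortho-lithiated carbamate 13 (not isolated)
Conditions: s-BuLi, TMEDA, THF, −78 °C → rt; then H2O
Reagents that add atoms: none
Why: Directed ortho-metalation followed by anionic ortho-Fries rearrangement, in which the carbamate (the strongest director present) is lithiated at its only free ortho carbon and the carbamoyl group migrates from oxygen to that carbon on warming, fixing the regiochemistry.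

Step 9
Reactants: 14 N,N-diethyl-2-hydroxy-3-(propan-2-yloxy)benzamide
Product: 15 N,N-diethyl-2-methoxy-3-(propan-2-yloxy)benzamide
Conditions: MeI, K2CO3, DMF, rt
Reagents that add atoms: iodomethane, CI
Why: Williamson O-methylation of the salicylamide hydroxyl, which places the methyl ether next to the carbonyl carbon that becomes B-C4.

Step 10
Reactants: 15 N,N-diethyl-2-methoxy-3-(propan-2-yloxy)benzamide; 10 4,5-dimethoxy-7-methyl-2-(propan-2-yloxy)naphthalene-1-carbaldehyde
Product: 18 racemic 3-ArA-7-methoxy-6-(propan-2-yloxy)-2-benzofuran-1(3H)-one, via ortho-lithiated benzamide 16 (not isolated), via hydroxy amide adduct 17 (not isolated)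
Conditions: 15, s-BuLi, TMEDA, THF, −78 °C; then 10, −78 °C → rt; H2O; crude adduct, TsOH·H2O (10 mol %), toluene, reflux
Reagents that add atoms: none
Why: Directed ortho-metalation of the tertiary benzamide at its single free ortho position (the amide outranks the isopropoxy group), 1,2-addition of the aryllithium to the aldehyde and acid-catalysed lactonization with loss of diethylamine should give the 3-arylphthalide, whose one stereocentre forms racemic and is removed in step 12.

Step 11
Reactants: 18 racemic 3-ArA-7-methoxy-6-(propan-2-yloxy)-2-benzofuran-1(3H)-one; 19 (E)-1-bromoprop-1-ene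
Product: 21 3-ArA-7-methoxy-1-[(E)-prop-1-en-1-yl]-6-(propan-2-yloxy)-1,3-dihydro-2-benzofuran-1-ol (lactol; diastereomer mixture; ring-chain tautomer of the open hydroxy enone), via (E)-prop-1-enyllithium 20 (not isolated)
Conditions: 19, t-BuLi (2 equiv), Et2O, −78 °C; then 18, THF, −78 °C; H2O
Reagents that add atoms: none
Why: Bromine–lithium exchange with retention of alkene geometry, then 1,2-addition of the alkenyllithium to the lactone carbonyl, where the cyclic lithium hemiketalate persists at −78 °C and so prevents a second addition; the new hemiketal centre forms without control and vanishes on oxidation.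

Step 12
Reactants: 21 lactol 3-ArA-7-methoxy-1-[(E)-prop-1-en-1-yl]-6-(propan-2-yloxy)-1,3-dihydro-2-benzofuran-1-ol
Product: 22 (E)-1-[2-(ArA-carbonyl)-6-methoxy-5-(propan-2-yloxy)phenyl]but-2-en-1-one
Conditions: Dess–Martin periodinane, pyridine, CH2Cl2, 0 °C → rt
Reagents that add atoms: none
Why: Dess–Martin oxidation of the ring-opened tautomer, in which the secondary diaryl carbinol of the hydroxy enone is oxidized and the ring–chain equilibrium drains toward the 1,2-diacylbenzene, the tertiary hemiketal hydroxyl itself being inert.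

Step 13
Reactants: 22 (E)-1-[2-(ArA-carbonyl)-6-methoxy-5-(propan-2-yloxy)phenyl]but-2-en-1-one
Product: 23 4-ArA-4-hydroxy-8-methoxy-3-methyl-7-(propan-2-yloxy)-3,4-dihydronaphthalen-1(2H)-one (racemic diastereomer mixture)
Conditions: divided cell, reticulated vitreous carbon cathode, Pt anode, 0.1 M Et4NOTs in DMF, t-BuOH (5 equiv), controlled potential at the first reduction wave, 2 F/mol, high dilution, rt
Reagents that add atoms: none
Why: One electron from the cathode enters the 1,2-diacylbenzene and gives the hindered diaryl ketyl radical anion, whose carbon adds to the electron-poor beta-carbon of the neighbouring crotonoyl group; the resulting alpha-keto radical takes up the second electron, and the enolate and alkoxide are protonated by t-BuOH to the gamma-hydroxy ketone. The closest known reaction type is the electroreductive cyclization of a ketone onto a tethered alpha,beta-unsaturated carbonyl compound, the cathodic counterpart of the SmI2 ketyl–olefin coupling, and if the enone were reduced first its beta-carbon would attack the ketone carbon and form the same bond. The single ring formed (B-C1, B-C2, B-C3, B-C4, B-C4a, B-C8a) closes in the 6-endo-trig mode through the new B-C1 to B-C2 bond. The two new stereocentres (C3 and C4 of the tetralone) are under no control, form as a racemic diastereomer mixture and are both erased in step 14, so none is needed. The step needs attack at the beta-carbon in preference to the alpha-carbon (5-exo), and cyclization in preference to pinacol coupling, hydrodimerization or plain reduction to the diarylmethanol: polarity matching of the nucleophilic ketyl with the beta-carbon, the ortho arrangement that holds the two groups within bonding distance, the persistence of the diaryl ketyl, a weak hindered proton donor and dilute solution should secure this. Electrolysis at the first wave should stop at 23 because its electron-rich aryl alkyl ketone is reduced only at a more negative potential.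

Step 14
Reactants: 23 4-ArA-4-hydroxy-8-methoxy-3-methyl-7-(propan-2-yloxy)-3,4-dihydronaphthalen-1(2H)-one
Product: 25 4-ArA-8-methoxy-3-methyl-7-(propan-2-yloxy)naphthalen-1-ol (racemic biaryl), via naphthalen-1(2H)-one tautomer 24 (not isolated)
Conditions: TsOH·H2O (cat.), toluene, 80 °C
Reagents that add atoms: none
Why: Acid-catalysed E1 dehydration of the doubly benzylic tertiary alcohol (the cation is stabilized by the electron-rich naphthyl group) gives the 3,4-ene, and keto–enol tautomerization then aromatizes the ring to the 1-naphthol, raising the hindered biaryl axis as a racemate and erasing both sp3 centres.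

Step 15
Reactants: 25 4-ArA-8-methoxy-3-methyl-7-(propan-2-yloxy)naphthalen-1-ol
Product: 26 4',5,5'-trimethoxy-2,7'-dimethyl-[1,1'-binaphthalene]-2',4,6-triol (CNP0288130.0, racemic biaryl)
Conditions: BCl3, CH2Cl2, −78 → 0 °C; then H2O
Reagents that add atoms: none
Why: Lewis acid dealkylation, in which BCl3 cleaves secondary alkyl (isopropyl) aryl ethers far faster than methyl aryl ethers at low temperature, and since no carbonyl group remains to deliver boron to a neighbouring methoxy group the three methyl ethers should survive.

**Compound list**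

1 | 1-methoxy-3,5-dimethylbenzene (3,5-dimethylanisole) | COc1cc(C)cc(C)c1 | starting material
2 | (2-methoxy-4,6-dimethylphenyl)lithium | [Li]c1c(C)cc(C)cc1OC | intermediate
3 | methyl 2-methoxy-4,6-dimethylbenzoate | COC(=O)c1c(C)cc(C)cc1OC | intermediate
4 | {[3-methoxy-2-(methoxycarbonyl)-5-methylphenyl]methyl}lithium | [Li]Cc1cc(C)cc(OC)c1C(=O)OC | intermediate
5 | methyl 2-methoxy-4-methyl-6-(2-oxopropyl)benzoate | COC(=O)c1c(CC(C)=O)cc(C)cc1OC | intermediate
6 | 8-methoxy-6-methylnaphthalene-1,3-diol | COc1cc(C)cc2cc(O)cc(O)c12 | intermediate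
7 | 8-methoxy-6-methyl-3-(propan-2-yloxy)naphthalen-1-ol | COc1cc(C)cc2cc(OC(C)C)cc(O)c12 | intermediate
8 | 1,8-dimethoxy-6-methyl-3-(propan-2-yloxy)naphthalene | COc1cc(C)cc2cc(OC(C)C)cc(OC)c12 | intermediate
9 | N-{[4,5-dimethoxy-7-methyl-2-(propan-2-yloxy)naphthalen-1-yl]methylidene}-N-methylmethanaminium dichlorophosphate | C[N+](C)=Cc1c(OC(C)C)cc(OC)c2c(OC)cc(C)cc12.[O-]P(=O)(Cl)Cl | intermediate
10 | 4,5-dimethoxy-7-methyl-2-(propan-2-yloxy)naphthalene-1-carbaldehyde | COc1cc(C)cc2c(C=O)c(OC(C)C)cc(OC)c12 | intermediate
11 | 2-(propan-2-yloxy)phenol | CC(C)Oc1ccccc1O | starting material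
12 | 2-(propan-2-yloxy)phenyl N,N-diethylcarbamate | CCN(CC)C(=O)Oc1ccccc1OC(C)C | intermediate
13 | {2-[(diethylcarbamoyl)oxy]-3-(propan-2-yloxy)phenyl}lithium | [Li]c1cccc(OC(C)C)c1OC(=O)N(CC)CC | intermediate
14 | N,N-diethyl-2-hydroxy-3-(propan-2-yloxy)benzamide | CCN(CC)C(=O)c1cccc(OC(C)C)c1O | intermediate
15 | N,N-diethyl-2-methoxy-3-(propan-2-yloxy)benzamide | CCN(CC)C(=O)c1cccc(OC(C)C)c1OC | intermediate
16 | [2-(diethylcarbamoyl)-3-methoxy-4-(propan-2-yloxy)phenyl]lithium | [Li]c1ccc(OC(C)C)c(OC)c1C(=O)N(CC)CC | intermediate
17 | 6-{[4,5-dimethoxy-7-methyl-2-(propan-2-yloxy)naphthalen-1-yl](hydroxy)methyl}-N,N-diethyl-2-methoxy-3-(propan-2-yloxy)benzamide (racemic) | CCN(CC)C(=O)c1c(OC)c(OC(C)C)ccc1C(O)c1c(OC(C)C)cc(OC)c2c(OC)cc(C)cc12 | intermediate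
18 | 3-[4,5-dimethoxy-7-methyl-2-(propan-2-yloxy)naphthalen-1-yl]-7-methoxy-6-(propan-2-yloxy)-2-benzofuran-1(3H)-one (racemic) | COc1c(OC(C)C)ccc2c1C(=O)OC2c1c(OC(C)C)cc(OC)c2c(OC)cc(C)cc12 | intermediate
19 | (E)-1-bromoprop-1-ene | C/C=C/Br | starting material
20 | (E)-prop-1-en-1-yllithium | C/C=C/[Li] | intermediate
21 | 3-[4,5-dimethoxy-7-methyl-2-(propan-2-yloxy)naphthalen-1-yl]-7-methoxy-1-[(E)-prop-1-en-1-yl]-6-(propan-2-yloxy)-1,3-dihydro-2-benzofuran-1-ol (diastereomer mixture, lactol form of the hydroxy enone) | C/C=C/C1(O)OC(c2c(OC(C)C)cc(OC)c3c(OC)cc(C)cc23)c2ccc(OC(C)C)c(OC)c21 | intermediate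
22 | (E)-1-{2-[4,5-dimethoxy-7-methyl-2-(propan-2-yloxy)naphthalene-1-carbonyl]-6-methoxy-5-(propan-2-yloxy)phenyl}but-2-en-1-one | C/C=C/C(=O)c1c(OC)c(OC(C)C)ccc1C(=O)c1c(OC(C)C)cc(OC)c2c(OC)cc(C)cc12 | intermediate
23 | 4-[4,5-dimethoxy-7-methyl-2-(propan-2-yloxy)naphthalen-1-yl]-4-hydroxy-8-methoxy-3-methyl-7-(propan-2-yloxy)-3,4-dihydronaphthalen-1(2H)-one (racemic diastereomer mixture) | CC1CC(=O)c2c(OC)c(OC(C)C)ccc2C1(O)c1c(OC(C)C)cc(OC)c2c(OC)cc(C)cc12 | intermediate
24 | 4-[4,5-dimethoxy-7-methyl-2-(propan-2-yloxy)naphthalen-1-yl]-8-methoxy-3-methyl-7-(propan-2-yloxy)naphthalen-1(2H)-one | CC1=C(c2c(OC(C)C)cc(OC)c3c(OC)cc(C)cc23)c2ccc(OC(C)C)c(OC)c2C(=O)C1 | intermediate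
25 | 4-[4,5-dimethoxy-7-methyl-2-(propan-2-yloxy)naphthalen-1-yl]-8-methoxy-3-methyl-7-(propan-2-yloxy)naphthalen-1-ol (racemic biaryl) | COc1cc(C)cc2c(-c3c(C)cc(O)c4c(OC)c(OC(C)C)ccc34)c(OC(C)C)cc(OC)c12 | intermediate
26 | 4',5,5'-trimethoxy-2,7'-dimethyl-[1,1'-binaphthalene]-2',4,6-triol (CNP0288130.0) | COc1cc(C)cc2c(-c3c(C)cc(O)c4c(OC)c(O)ccc34)c(O)cc(OC)c12 | target

**Step count**

Total steps: 15.
Longest linear sequence: 12 steps (steps 1 to 6, then 10 to 15); the benzamide branch (steps 7 to 9) joins at step 10.

**Steps most likely to fail**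

Step 13. The ketyl may be protonated and reduced on to the diarylmethanol, or couple intermolecularly (pinacol or hydrodimer), before the twisted and crowded carbonyl groups reach the geometry for ring closure. The fallback sets out from 18 and returns at 23, forming the same B-C1 to B-C2 bond by polar means. LDA (THF, −78 °C) deprotonates 18 at C3 to the lithiated phthalide [1-ArA-4-methoxy-3-oxo-5-(propan-2-yloxy)-1,3-dihydro-2-benzofuran-1-yl]lithium F1, which adds in Michael fashion to methyl (E)-but-2-enoate. The ester enolate then closes onto the lactone carbonyl (Dieckmann) to give methyl 4-ArA-4-hydroxy-8-methoxy-3-methyl-1-oxo-7-(propan-2-yloxy)-1,2,3,4-tetrahydronaphthalene-2-carboxylate F2. Krapcho dealkoxycarbonylation (LiCl, wet DMSO, heat) should then give 23, and the route continues with step 14.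

Step 11. The alkenyllithium may act as a base toward the acidic C3–H of the phthalide, or add a second time (1,2 or conjugate) to enone set free by early collapse of the hemiketalate. The fallback sets out from 18 and returns at 22. i-Bu2AlH (toluene, −78 °C) reduces the lactone to the lactol 3-ArA-7-methoxy-6-(propan-2-yloxy)-1,3-dihydro-2-benzofuran-1-ol F3. (E)-Prop-1-enylmagnesium bromide F4, made from 19 and Mg in THF and used in excess (its alkene geometry is of no consequence later), opens F3 through its hydroxy aldehyde form to the diol (E)-1-{2-[ArA(hydroxy)methyl]-6-methoxy-5-(propan-2-yloxy)phenyl}but-2-en-1-ol F5. Dess–Martin periodinane in excess then oxidizes both carbinols and should give 22.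

Step 10. Addition between the two hindered partners may be slow, so that the lithiated benzamide self-condenses on warming before it reaches the donor-deactivated aldehyde. The fallback sets out from 8 and 15 and returns at 18 with the polarity reversed. NBS (MeCN, 0 °C) brominates 8 at the position formylated in step 6 to give 1-bromo-4,5-dimethoxy-7-methyl-2-(propan-2-yloxy)naphthalene F6. Compound 15 is lithiated as in step 10 (to 16) and quenched with DMF to N,N-diethyl-6-formyl-2-methoxy-3-(propan-2-yloxy)benzamide F7. Bromine–lithium exchange of F6 with n-BuLi (THF, −78 °C) gives [4,5-dimethoxy-7-methyl-2-(propan-2-yloxy)naphthalen-1-yl]lithium F8, which adds to the unhindered formyl group of F7 to give 17, and TsOH in hot toluene closes 18.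

**Further compounds**

F1 | step 13 | [1-[4,5-dimethoxy-7-methyl-2-(propan-2-yloxy)naphthalen-1-yl]-4-methoxy-3-oxo-5-(propan-2-yloxy)-1,3-dihydro-2-benzofuran-1-yl]lithium | [Li]C1(c2c(OC(C)C)cc(OC)c3c(OC)cc(C)cc23)OC(=O)c2c(OC)c(OC(C)C)ccc21
F2 | step 13 | methyl 4-[4,5-dimethoxy-7-methyl-2-(propan-2-yloxy)naphthalen-1-yl]-4-hydroxy-8-methoxy-3-methyl-1-oxo-7-(propan-2-yloxy)-1,2,3,4-tetrahydronaphthalene-2-carboxylate (diastereomer mixture) | COC(=O)C1C(C)C(O)(c2c(OC(C)C)cc(OC)c3c(OC)cc(C)cc23)c2ccc(OC(C)C)c(OC)c2C1=O
F3 | step 11 | 3-[4,5-dimethoxy-7-methyl-2-(propan-2-yloxy)naphthalen-1-yl]-7-methoxy-6-(propan-2-yloxy)-1,3-dihydro-2-benzofuran-1-ol | OC1OC(c2c(OC(C)C)cc(OC)c3c(OC)cc(C)cc23)c2ccc(OC(C)C)c(OC)c21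
F4 | step 11 | (E)-prop-1-en-1-ylmagnesium bromide | C/C=C/[Mg]Br
F5 | step 11 | (E)-1-{2-[[4,5-dimethoxy-7-methyl-2-(propan-2-yloxy)naphthalen-1-yl](hydroxy)methyl]-6-methoxy-5-(propan-2-yloxy)phenyl}but-2-en-1-ol | C/C=C/C(O)c1c(OC)c(OC(C)C)ccc1C(O)c1c(OC(C)C)cc(OC)c2c(OC)cc(C)cc12
F6 | step 10 | 1-bromo-4,5-dimethoxy-7-methyl-2-(propan-2-yloxy)naphthalene | COc1cc(C)cc2c(Br)c(OC(C)C)cc(OC)c12
F7 | step 10 | N,N-diethyl-6-formyl-2-methoxy-3-(propan-2-yloxy)benzamide | CCN(CC)C(=O)c1c(C=O)ccc(OC(C)C)c1OC
F8 | step 10 | [4,5-dimethoxy-7-methyl-2-(propan-2-yloxy)naphthalen-1-yl]lithium | [Li]c1c(OC(C)C)cc(OC)c2c(OC)cc(C)cc12
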